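**Retrosynthetic overview**

1. Atoms are numbered C1–C28 by their position in the target SMILES. The route rests on rings C (C28, C3, C4, C10, C11) and D (C4, O5, C6, C8, C10): a fused butenolide with carbonyl C6 between O5 and C8, the [2+2+1] retron of aldehyde C4=O5, alkyne C10≡C8 and CO once the C10=C11 alkene is moved to C8=C10.
2. A conjugated butenolide carrying C11–H would lose C4–H (2-oxidofuran) or a C25 proton before C11–H. The ynal therefore carries C11=C12 instead, the key step gives a dienolide (C8=C10, C11=C12), and the alkene transposition becomes a 1,6-hydride addition at C12 with kinetic protonation at C8.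
3. Ynal: C4 aldehyde from an acetal; lactone E (C13–C14) by reductive vinylogous Mannich reaction on the ring B lactam, then conjugate reduction; propynyl on C11 by Sonogashira coupling of a tetramic acid triflate.
4. Ring B by Dieckmann closure (C11–C12) of an N-acetyl azepanone β-keto ester; C28 and C3 by iridium-catalysed branched allylation; ring A by rhodium-catalysed N–H insertion.
5. Ring order: A, then B, then E, then C and D together in the key step.

Key step: step 14

Remark on the chemistry: the tetramic acid of step 7 is drawn as its diketo tautomer; the C28/C3 relative configuration from step 4 is assigned by analogy with cyclic β-keto esters and should be confirmed on that tetramic acid before going on.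

**Route**

Step 1
Reactants: 1 tert-butyl 2-oxopiperidine-1-carboxylate; 2 ethyl diazoacetate
Product: 4 ethyl 7-[(tert-butoxycarbonyl)amino]-2-diazo-3-oxoheptanoate, via ethyl lithiodiazoacetate 3 (not isolated)
Conditions: LiN(i-Pr)2, THF, −78 °C; then 1, −78 °C; AcOH quench
Reagents that add atoms: none
Why: Nucleophilic acyl substitution (ring-opening C-acylation of an N-acyl lactam): the lithiated diazo ester should add to the imide-type carbonyl and the carbamate anion leaves, giving the chain N21–C22…C26 with the diazo carbon (C28) between C26=O and the ester carbon C11.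

Step 2
Reactants: 4 ethyl 7-[(tert-butoxycarbonyl)amino]-2-diazo-3-oxoheptanoate
Product: 5 1-tert-butyl 2-ethyl 3-oxoazepane-1,2-dicarboxylate (racemic)
Conditions: Rh2(OAc)4 (1 mol%), CH2Cl2, 40 °C
Reagents that add atoms: none
Why: Rhodium-carbenoid intramolecular N–H insertion into the carbamate should close ring A (N21–C28) and place the ester regiospecifically between N21 and the C26 ketone, which direct carboxylation of an azepan-3-one would not do reliably.

Step 3
Reactants: 6 (E)-pent-2-en-1-ol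
Product: 7 methyl (E)-pent-2-en-1-yl carbonate
Conditions: ClCO2Me, pyridine, CH2Cl2, 0 °C
Reagents that add atoms: methyl chloroformate, COC(=O)Cl
Why: O-acylation of the primary allylic alcohol gives the carbonate leaving group needed for iridium allyl chemistry.

Step 4
Reactants: 5 1-tert-butyl 2-ethyl 3-oxoazepane-1,2-dicarboxylate; 7 methyl (E)-pent-2-en-1-yl carbonate
Product: 8 1-tert-butyl 2-ethyl (2S)-3-oxo-2-[(3S)-pent-1-en-3-yl]azepane-1,2-dicarboxylate
Conditions: [Ir(cod)Cl]2 (2 mol%), binaphthol-derived N,N-bis(1-phenylethyl)phosphoramidite (4 mol%, enantiomer chosen for 3S), TBD (10 mol%), LiBr (1 equiv), THF, 25 °C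
Reagents that add atoms: none
Why: Iridium-catalysed branched-selective allylic alkylation of a cyclic β-keto ester: the enolate of 5 (C28 is labile, so both enantiomers pass through one enolate) should attack the ethyl-bearing terminus of the (π-allyl)iridium–phosphoramidite complex anti to the metal, the ligand fixing C3 (3S) and the chelated enolate face fixing C28 (2S), with the relative configuration assigned by analogy.

Step 5
Reactants: 8 1-tert-butyl 2-ethyl (2S)-3-oxo-2-[(3S)-pent-1-en-3-yl]azepane-1,2-dicarboxylate; 9 acetyl chloride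
Product: 11 ethyl (2S)-1-acetyl-3-oxo-2-[(3S)-pent-1-en-3-yl]azepane-2-carboxylate, via secondary amine 10 (not isolated)
Conditions: TFA, CH2Cl2, 0 °C to rt; evaporate; then AcCl, Et3N, DMAP (cat.), CH2Cl2, 0 °C to rt
Reagents that add atoms: none
Why: Acidolysis of the tert-butyl carbamate followed by N-acylation of the hindered secondary amine with the small acyl chloride; the acetyl group supplies C13 and C12 of ring B.

Step 6
Reactants: 11 ethyl (2S)-1-acetyl-3-oxo-2-[(3S)-pent-1-en-3-yl]azepane-2-carboxylate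
Product: 13 ethyl (2S)-1-acetyl-2-[(2R)-1,1-dimethoxybutan-2-yl]-3-oxoazepane-2-carboxylate, via aldehyde 12 (not isolated)
Conditions: O3, CH2Cl2/MeOH, −78 °C; Me2S, −78 °C to rt; then HC(OMe)3, p-TsOH·H2O (cat.), MeOH, rt
Reagents that add atoms: ozone, [O-][O+]=O (carbonyl oxygen of 12); trimethyl orthoformate, COC(OC)OC (the two methoxy groups of 13)
Why: Ozonolysis of the only alkene gives the C4 aldehyde, which is masked at once by acid-catalysed acetalisation (the C26 ketone next to quaternary C28 should not ketalise), so the epimerisable C3–H aldehyde is not carried through the basic steps.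

Step 7
Reactants: 13 ethyl (2S)-1-acetyl-2-[(2R)-1,1-dimethoxybutan-2-yl]-3-oxoazepane-2-carboxylate
Product: 14 (9aS)-9a-[(2R)-1,1-dimethoxybutan-2-yl]-5,6,7,8-tetrahydro-1H-pyrrolo[1,2-a]azepine-1,3,9(2H,9aH)-trione
Conditions: LiN(i-Pr)2 (3.2 equiv), THF, −78 to 0 °C; AcOH quench at −78 °C
Reagents that add atoms: none
Why: Dieckmann (Lacey-type) condensation: with the C26 ketone held as its C25 enolate, the acetamide enolate (C12) should attack the C11 ester in a 5-exo-trig closure and expel ethoxide, formation of the acidic tetramate driving the closure of ring B.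

Step 8
Reactants: 14 (9aS)-9a-[(2R)-1,1-dimethoxybutan-2-yl]-5,6,7,8-tetrahydro-1H-pyrrolo[1,2-a]azepine-1,3,9(2H,9aH)-trione
Product: 15 (9aR)-9a-[(2R)-1,1-dimethoxybutan-2-yl]-3,9-dioxo-5,6,7,8,9,9a-hexahydro-3H-pyrrolo[1,2-a]azepin-1-yl trifluoromethanesulfonate
Conditions: PhNTf2, Et3N, DMAP (cat.), CH2Cl2, 0 °C to rt
Reagents that add atoms: N-phenylbis(trifluoromethanesulfonimide), O=S(=O)(N(c1ccccc1)S(=O)(=O)C(F)(F)F)C(F)(F)F
Why: O-sulfonylation of a vinylogous acid: triethylamine deprotonates only the tetramic acid and not the C25 ketone protons, so the enol triflate should form selectively at C11–O.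

Step 9
Reactants: 15 (9aR)-9a-[(2R)-1,1-dimethoxybutan-2-yl]-3,9-dioxo-5,6,7,8,9,9a-hexahydro-3H-pyrrolo[1,2-a]azepin-1-yl trifluoromethanesulfonate; 16 propyne
Product: 17 (9aR)-9a-[(2R)-1,1-dimethoxybutan-2-yl]-1-(prop-1-yn-1-yl)-5,6,7,8-tetrahydro-3H-pyrrolo[1,2-a]azepine-3,9(9aH)-dione
Conditions: Pd(PPh3)2Cl2 (5 mol%), CuI (10 mol%), Et3N, DMF, propyne (3 equiv, solution in THF), rt
Reagents that add atoms: none
Why: Sonogashira coupling of the electron-poor enol triflate should install C10≡C8–C9 on C11 and keep C11=C12.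

Step 10
Reactants: 18 3-methylfuran-2(5H)-one
Product: 19 3-methyl-2-(triisopropylsilyloxy)furan
Conditions: TIPSOTf, Et3N, CH2Cl2, 0 °C
Reagents that add atoms: triisopropylsilyl trifluoromethanesulfonate, CC(C)[Si](OS(=O)(=O)C(F)(F)F)(C(C)C)C(C)C
Why: Soft enolisation and O-silylation of the butenolide gives the aromatic 2-silyloxyfuran (silyl dienol ether formation).

Step 11
Reactants: 17 (9aR)-9a-[(2R)-1,1-dimethoxybutan-2-yl]-1-(prop-1-yn-1-yl)-5,6,7,8-tetrahydro-3H-pyrrolo[1,2-a]azepine-3,9(9aH)-dione; 19 3-methyl-2-(triisopropylsilyloxy)furan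
Product: 21 (3S,9aR)-9a-[(2R)-1,1-dimethoxybutan-2-yl]-3-[(2S)-4-methyl-5-oxo-2,5-dihydrofuran-2-yl]-1-(prop-1-yn-1-yl)-3,5,6,7,8,9a-hexahydro-9H-pyrrolo[1,2-a]azepin-9-one, via N,O-silyl acetal 20 (not isolated)
Conditions: IrCl(CO)(PPh3)2 (2 mol%), (Me2HSi)2O (2 equiv), toluene, rt; then 19 (2 equiv), PhCO2H (1.1 equiv), MeCN, −20 °C to rt
Reagents that add atoms: none
Why: Reductive vinylogous Mukaiyama–Mannich reaction of a tertiary lactam: iridium-catalysed 1,2-hydrosilylation of the amide C13=O gives 20, which ionises to the conjugated cyclic iminium (aromatisation is blocked by quaternary C28); 19 should attack C13 (C11 is fully substituted) from the face opposite the C3 side chain on C28 (13S), and the usual threo preference of 2-silyloxyfurans with cyclic iminium ions should set 14S.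

Step 12
Reactants: 21 (3S,9aR)-9a-[(2R)-1,1-dimethoxybutan-2-yl]-3-[(2S)-4-methyl-5-oxo-2,5-dihydrofuran-2-yl]-1-(prop-1-yn-1-yl)-3,5,6,7,8,9a-hexahydro-9H-pyrrolo[1,2-a]azepin-9-one
Product: 23 (3S,9aR)-9a-[(2R)-1,1-dimethoxybutan-2-yl]-3-[(2S,4S)-4-methyl-5-oxooxolan-2-yl]-1-(prop-1-yn-1-yl)-3,5,6,7,8,9a-hexahydro-9H-pyrrolo[1,2-a]azepin-9-one, via silyl ketene acetal 22 (not isolated)
Conditions: [(Ph3P)CuH]6 (5 mol%), PhMe2SiH (1.5 equiv), toluene, rt; then AcOH, THF, −78 to 0 °C
Reagents that add atoms: none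
Why: Copper hydride conjugate reduction of the butenolide: hydride adds to C15, and protonation of 22 at C16 from the face away from the C14 substituent should give the cis lactone (16S); the unactivated enyne and the hindered ketone should not be reduced by the phosphine copper hydride.

Step 13
Reactants: 23 (3S,9aR)-9a-[(2R)-1,1-dimethoxybutan-2-yl]-3-[(2S,4S)-4-methyl-5-oxooxolan-2-yl]-1-(prop-1-yn-1-yl)-3,5,6,7,8,9a-hexahydro-9H-pyrrolo[1,2-a]azepin-9-one
Product: 24 (2R)-2-[(3S,9aR)-3-[(2S,4S)-4-methyl-5-oxooxolan-2-yl]-9-oxo-1-(prop-1-yn-1-yl)-3,5,6,7,8,9-hexahydro-9aH-pyrrolo[1,2-a]azepin-9a-yl]butanal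
Conditions: 1 M aq. HCl, THF, 0 °C to rt; cold aq. NaHCO3; used at once
Reagents that add atoms: water, O
Why: Acid-catalysed acetal hydrolysis; N21 is protonated throughout, which suppresses retro-Mannich cleavage, and the short exposure at low temperature should leave C3 intact.

Step 14
Reactants: 24 (2R)-2-[(3S,9aR)-3-[(2S,4S)-4-methyl-5-oxooxolan-2-yl]-9-oxo-1-(prop-1-yn-1-yl)-3,5,6,7,8,9-hexahydro-9aH-pyrrolo[1,2-a]azepin-9a-yl]butanal
Product: 25 dienolide with rings A–E, butenolide ring D (C8=C10) fused to ring C and C11=C12 in ring B (C3 R, C4 S, C13 S, C14 S, C16 S, C28 R)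
Conditions: Mo(CO)6 (1.2 equiv), DMSO (5 equiv), toluene (degassed), 100 °C
Reagents that add atoms: molybdenum hexacarbonyl, O=C=[Mo](=C=O)(=C=O)(=C=O)(=C=O)=C=O (one CO becomes C6 and its oxygen)
Why: Zerovalent molybdenum, with DMSO freeing coordination sites, should bind the C10≡C8 alkyne and the C4=O5 aldehyde and couple them oxidatively to an oxamolybdacyclopentene (C4–C10), after which CO inserts into the Mo–C8 bond (C8–C6) and reductive elimination forms C6–O5; the closest known reaction is the Mo(CO)6/DMSO hetero-Pauson–Khand cyclocarbonylation of 1,6-ynals to bicyclic butenolides. Ring C (C28, C3, C4, C10, C11) closes in the oxidative cyclisation as a 5-exo-type closure of the 1,6-ynal onto alkyne carbon C10, and ring D (C4, O5, C6, C8, C10) closes by the carbonylative C–O reductive elimination on the metallacycle. The only new stereocentre, C4, is controlled by C3: in the oxametallacycle the metal-bound oxygen should turn away from the C3 ethyl group, so O5 ends anti to ethyl and C4–H lies on the convex face. The step needs aldehyde-over-ketone selectivity, secured because only C4=O5 can reach the alkyne (C26 is tied into ring A on the other face of C28), and it needs the two partners within reach, secured because the alkyne sits on sp2 C11 next to C28 so that no C11 stereocentre has to be matched. Retro-Mannich loss of the side chain is disfavoured because the required iminium at C28 would sit next to the C26 carbonyl, and the non-basic medium limits epimerisation at C3.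

Step 15
Reactants: 25 dienolide (C8=C10, C11=C12)
Product: 27 CNP0315436.2 (C3 R, C4 S, C8 R, C13 S, C14 S, C16 S, C28 R), via silyl dienol ether 26 (not isolated)
Conditions: [(Ph3P)CuH]6 (10 mol%), PhMe2SiH (1.5 equiv), toluene, 0 °C to rt; then AcOH (3 equiv), Bu4NF (1.2 equiv), THF, −78 °C
Reagents that add atoms: none
Why: Copper hydride conjugate reduction in its 1,6-mode: hydride should add to the unhindered δ-carbon C12 (the β-carbon C10 is fully substituted) to give the cross-conjugated silyl ketene acetal 26, and buffered fluoride-induced protonation of the derived dienolate should occur kinetically at the α-carbon C8 from the face of C4–H (away from C3 across the planar ring D), which sets C8 and leaves the alkene at C10=C11.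

**Compound list**

1 | tert-butyl 2-oxopiperidine-1-carboxylate | O=C1CCCCN1C(=O)OC(C)(C)C | starting material
2 | ethyl diazoacetate | CCOC(=O)C=[N+]=[N-] | starting material
3 | ethyl lithiodiazoacetate (formed in the flask) | [Li]C(=[N+]=[N-])C(=O)OCC | intermediate
4 | ethyl 7-[(tert-butoxycarbonyl)amino]-2-diazo-3-oxoheptanoate | CCOC(=O)C(=[N+]=[N-])C(=O)CCCCNC(=O)OC(C)(C)C | intermediate
5 | 1-tert-butyl 2-ethyl 3-oxoazepane-1,2-dicarboxylate (racemic) | CCOC(=O)C1C(=O)CCCCN1C(=O)OC(C)(C)C | intermediate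
6 | (E)-pent-2-en-1-ol | CC/C=C/CO | starting material
7 | methyl (E)-pent-2-en-1-yl carbonate | CC/C=C/COC(=O)OC | intermediate
8 | 1-tert-butyl 2-ethyl (2S)-3-oxo-2-[(3S)-pent-1-en-3-yl]azepane-1,2-dicarboxylate | CC[C@@H](C=C)[C@]1(C(=O)OCC)N(C(=O)OC(C)(C)C)CCCCC1=O | intermediate
9 | acetyl chloride | CC(Cl)=O | starting material
10 | ethyl (2S)-3-oxo-2-[(3S)-pent-1-en-3-yl]azepane-2-carboxylate (not isolated) | CC[C@@H](C=C)[C@]1(C(=O)OCC)NCCCCC1=O | intermediate
11 | ethyl (2S)-1-acetyl-3-oxo-2-[(3S)-pent-1-en-3-yl]azepane-2-carboxylate | CC[C@@H](C=C)[C@]1(C(=O)OCC)N(C(C)=O)CCCCC1=O | intermediate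
12 | ethyl (2S)-1-acetyl-3-oxo-2-[(2R)-1-oxobutan-2-yl]azepane-2-carboxylate (not isolated) | CC[C@@H](C=O)[C@]1(C(=O)OCC)N(C(C)=O)CCCCC1=O | intermediate
13 | ethyl (2S)-1-acetyl-2-[(2R)-1,1-dimethoxybutan-2-yl]-3-oxoazepane-2-carboxylate | CC[C@@H](C(OC)OC)[C@]1(C(=O)OCC)N(C(C)=O)CCCCC1=O | intermediate
14 | (9aS)-9a-[(2R)-1,1-dimethoxybutan-2-yl]-5,6,7,8-tetrahydro-1H-pyrrolo[1,2-a]azepine-1,3,9(2H,9aH)-trione (tetramic acid, diketo form) | CC[C@@H](C(OC)OC)[C@]12C(=O)CC(=O)N1CCCCC2=O | intermediate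
15 | (9aR)-9a-[(2R)-1,1-dimethoxybutan-2-yl]-3,9-dioxo-5,6,7,8,9,9a-hexahydro-3H-pyrrolo[1,2-a]azepin-1-yl trifluoromethanesulfonate | CC[C@@H](C(OC)OC)[C@]12C(OS(=O)(=O)C(F)(F)F)=CC(=O)N1CCCCC2=O | intermediate
16 | propyne | CC#C | starting material
17 | (9aR)-9a-[(2R)-1,1-dimethoxybutan-2-yl]-1-(prop-1-yn-1-yl)-5,6,7,8-tetrahydro-3H-pyrrolo[1,2-a]azepine-3,9(9aH)-dione | CC[C@@H](C(OC)OC)[C@]12C(C#CC)=CC(=O)N1CCCCC2=O | intermediate
18 | 3-methylfuran-2(5H)-one | CC1=CCOC1=O | starting material
19 | 3-methyl-2-(triisopropylsilyloxy)furan | Cc1ccoc1O[Si](C(C)C)(C(C)C)C(C)C | intermediate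
20 | (9aR)-9a-[(2R)-1,1-dimethoxybutan-2-yl]-1-(prop-1-yn-1-yl)-3-[(1,1,3,3-tetramethyldisiloxanyl)oxy]-3,5,6,7,8,9a-hexahydro-9H-pyrrolo[1,2-a]azepin-9-one (C13 epimers, not isolated) | CC[C@@H](C(OC)OC)[C@]12C(C#CC)=CC(O[Si](C)(C)O[SiH](C)C)N1CCCCC2=O | intermediate
21 | (3S,9aR)-9a-[(2R)-1,1-dimethoxybutan-2-yl]-3-[(2S)-4-methyl-5-oxo-2,5-dihydrofuran-2-yl]-1-(prop-1-yn-1-yl)-3,5,6,7,8,9a-hexahydro-9H-pyrrolo[1,2-a]azepin-9-one | CC[C@@H](C(OC)OC)[C@]12C(C#CC)=C[C@@H]([C@@H]3C=C(C)C(=O)O3)N1CCCCC2=O | intermediate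
22 | (3S,9aR)-9a-[(2R)-1,1-dimethoxybutan-2-yl]-3-[(2S)-5-{[dimethyl(phenyl)silyl]oxy}-4-methyl-2,3-dihydrofuran-2-yl]-1-(prop-1-yn-1-yl)-3,5,6,7,8,9a-hexahydro-9H-pyrrolo[1,2-a]azepin-9-one (not isolated) | CC[C@@H](C(OC)OC)[C@]12C(C#CC)=C[C@@H]([C@@H]3CC(C)=C(O[Si](C)(C)c4ccccc4)O3)N1CCCCC2=O | intermediate
23 | (3S,9aR)-9a-[(2R)-1,1-dimethoxybutan-2-yl]-3-[(2S,4S)-4-methyl-5-oxooxolan-2-yl]-1-(prop-1-yn-1-yl)-3,5,6,7,8,9a-hexahydro-9H-pyrrolo[1,2-a]azepin-9-one | CC[C@@H](C(OC)OC)[C@]12C(C#CC)=C[C@@H]([C@@H]3C[C@H](C)C(=O)O3)N1CCCCC2=O | intermediate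
24 | (2R)-2-[(3S,9aR)-3-[(2S,4S)-4-methyl-5-oxooxolan-2-yl]-9-oxo-1-(prop-1-yn-1-yl)-3,5,6,7,8,9-hexahydro-9aH-pyrrolo[1,2-a]azepin-9a-yl]butanal (enyne ynal, key-step precursor) | CC[C@@H](C=O)[C@]12C(C#CC)=C[C@@H]([C@@H]3C[C@H](C)C(=O)O3)N1CCCCC2=O | intermediate
25 | dienolide, key-step product: rings A–E, butenolide ring D (C8=C10) fused to ring C, C11=C12 in ring B; O5 anti to the C3 ethyl group (C3 R, C4 S, C13 S, C14 S, C16 S, C28 R) | CC[C@H]1[C@@H]2OC(=O)C(C)=C2C2=C[C@@H]([C@@H]3C[C@H](C)C(=O)O3)N3CCCCC(=O)[C@]213 | intermediate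
26 | silyl dienol ether from 25: C6(OSiMe2Ph)=C8 ketene acetal, C10=C11, C12H2 (not isolated) | CC[C@H]1[C@@H]2OC(O[Si](C)(C)c3ccccc3)=C(C)C2=C2C[C@@H]([C@@H]3C[C@H](C)C(=O)O3)N3CCCCC(=O)[C@]213 | intermediate
27 | CNP0315436.2: C10=C11 alkene, C8–H cis to C4–H (C3 R, C4 S, C8 R, C13 S, C14 S, C16 S, C28 R) | CC[C@H]1[C@@H]2OC(=O)[C@H](C)C2=C2C[C@@H]([C@@H]3C[C@H](C)C(=O)O3)N3CCCCC(=O)[C@]213 | target

**Step count**

Total: 15 steps. Longest linear sequence: 13 steps (steps 1, 2, 4–9 and 11–15, from 1).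

**Steps most likely to fail**

Step 11. The iminium may be captured with poor selectivity: attack at the alkyne terminus C8 (1,6-addition) instead of C13, hydrosilylation of the alkyne or ketone competing with reduction of the lactam, or low facial or threo selectivity. The fallback sets out from 15 and comes back at 23; it changes the order so that the iminium carries the triflate and no alkyne. Triflate 15 should be hydrosilylated under the same iridium conditions to the N,O-silyl acetal F1 and treated with 19 to give the butenolide triflate F2. Copper hydride reduction with PhMe2SiH should pass through the silyl ketene acetal F3 and, after protonation with AcOH, give the lactone triflate F4. Sonogashira coupling of F4 with propyne 16 (Pd(PPh3)2Cl2, CuI, Et3N) should then give 23.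

Step 14. At 100 °C the β-amino aldehyde may epimerise at C3 or fragment by retro-Mannich cleavage of C28–C3 before oxidative cyclisation sets in, or the amine and the conjugated enyne may hold molybdenum in unproductive complexes. The fallback sets out from 24 and comes back at 25; it separates the two bond-forming events and runs the first at room temperature. Cp2Ti(PMe3)2 (1.1 equiv, THF, rt) should couple alkyne and aldehyde to the oxatitanacyclopentene F5. Iodine at −78 °C should cleave the Ti–C8 bond and, after aqueous work-up, give the (Z)-iodo allylic alcohol F6. Palladium-catalysed carbonylative lactonisation (Pd(PPh3)4, CO 1 atm, Et3N, MeCN, 60 °C) should then close ring D to 25.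

Step 15. Hydride may add 1,4 (at C10) instead of 1,6, protonation may take place at C11 (returning a conjugated butenolide) or from the wrong face of C8, and the C26 ketone may be hydrosilylated. The fallback sets out from 25 and comes back at 27; it uses neither hydride reagent nor base for the transposition. (naphthalene)Cr(CO)3 (cat.), H2, acetone should bring about 1,4-hydrogenation of the s-cis diene C8=C10–C11=C12, adding hydrogen to C8 and C12 and leaving C10=C11. If hydrogen enters C8 from the concave face, the product is the C8 epimer F7. In F7, C8–H is the most acidic C–H, so LiN(SiMe3)2 (1.05 equiv, THF, −78 °C) should give the lithium dienolate F8, and kinetic protonation with AcOH should then give 27.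

**Further compounds**

F1 | step 11 | (9aR)-9a-[(2R)-1,1-dimethoxybutan-2-yl]-9-oxo-3-[(1,1,3,3-tetramethyldisiloxanyl)oxy]-5,6,7,8,9,9a-hexahydro-3H-pyrrolo[1,2-a]azepin-1-yl trifluoromethanesulfonate (C13 epimers) | CC[C@@H](C(OC)OC)[C@]12C(OS(=O)(=O)C(F)(F)F)=CC(O[Si](C)(C)O[SiH](C)C)N1CCCCC2=O
F2 | step 11 | (3S,9aR)-9a-[(2R)-1,1-dimethoxybutan-2-yl]-3-[(2S)-4-methyl-5-oxo-2,5-dihydrofuran-2-yl]-9-oxo-5,6,7,8,9,9a-hexahydro-3H-pyrrolo[1,2-a]azepin-1-yl trifluoromethanesulfonate | CC[C@@H](C(OC)OC)[C@]12C(OS(=O)(=O)C(F)(F)F)=C[C@@H]([C@@H]3C=C(C)C(=O)O3)N1CCCCC2=O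
F3 | step 11 | silyl ketene acetal of F2 after hydride addition at C15 (C18–OSiMe2Ph) | CC[C@@H](C(OC)OC)[C@]12C(OS(=O)(=O)C(F)(F)F)=C[C@@H]([C@@H]3CC(C)=C(O[Si](C)(C)c4ccccc4)O3)N1CCCCC2=O
F4 | step 11 | (3S,9aR)-9a-[(2R)-1,1-dimethoxybutan-2-yl]-3-[(2S,4S)-4-methyl-5-oxooxolan-2-yl]-9-oxo-5,6,7,8,9,9a-hexahydro-3H-pyrrolo[1,2-a]azepin-1-yl trifluoromethanesulfonate | CC[C@@H](C(OC)OC)[C@]12C(OS(=O)(=O)C(F)(F)F)=C[C@@H]([C@@H]3C[C@H](C)C(=O)O3)N1CCCCC2=O
F5 | step 14 | oxatitanacyclopentene: ring C closed (C4–C10), Cp2Ti bridging O5 and C8 (cyclopentadienyl rings drawn σ-bonded) | CC[C@H]1[C@@H]2O[Ti](C3C=CC=C3)(C3C=CC=C3)C(C)=C2C2=C[C@@H]([C@@H]3C[C@H](C)C(=O)O3)N3CCCCC(=O)[C@]213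
F6 | step 14 | (Z)-iodo allylic alcohol: ring C closed, C4–OH (4S), exocyclic C10=C8(I)CH3 with iodine cis to C4 | CC[C@H]1[C@H](O)/C(=C(/C)I)C2=C[C@@H]([C@@H]3C[C@H](C)C(=O)O3)N3CCCCC(=O)[C@]213
F7 | step 15 | C8 epimer of 27 (8S) | CC[C@H]1[C@@H]2OC(=O)[C@@H](C)C2=C2C[C@@H]([C@@H]3C[C@H](C)C(=O)O3)N3CCCCC(=O)[C@]213
F8 | step 15 | lithium dienolate of 27 (C6(OLi)=C8, C10=C11) | CC[C@H]1[C@@H]2OC(O[Li])=C(C)C2=C2C[C@@H]([C@@H]3C[C@H](C)C(=O)O3)N3CCCCC(=O)[C@]213
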